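In a one-step world, where partner, substrate and catalyst meet in a single step, the rate follows the coupling partner present at that moment; this is the second chemist's view of the flask below.

all flasks: left-handed substrate 10 mM; right-handed substrate 10 mM; free catalyst 10 µM
- west: coupling partner 10 mM; impurity 2 µM; run made earlier
- north-west: coupling partner 10 mM; impurity 8.2 µM; run made earlier
- north: coupling partner 15 mM; impurity 4.1 µM; run made earlier
- flask: coupling partner 10.0 mM; impurity 4.1 µM

- west (time / h: left-handed product / %): 0.417: 1.6; 1.33: 1.3; 2.50: 4.5; 3.00: 5.3; 5.00: 9.1; 6.00: 9.5; 8.00: 10.0
- north-west (time / h: left-handed product / %): 0.417: 0.7; 1.33: 2.6; 2.50: 3.4; 3.00: 0.7; 5.00: 3.3; 6.00: 4.0; 8.00: 4.0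
- north (time / h: left-handed product / %): 1.50: 2.9; 3.00: 4.3; 5.00: 6.7; 6.00: 9.9; 8.00: 11.4

(each reading ± 1 percentage point)

- free catalyst is single-handed; left-handed substrate and right-handed substrate are mirror images of each other, charged as a racemate, each of them at the stated concentration
- what was read earlier has a scatter of 1 percentage point, one standard deviation

1. apparent order in coupling partner when 10% of the left-handed substrate and right-handed substrate together are converted (percent change of the rate of making left-handed product for one percent more coupling partner charged)

The first chemist looks at the last readings of the runs. The west run stands at 10.0% after 8.00 h, and the north-west run, with more impurity, at 4.0%. The north run, with more coupling partner, reaches 11.4%. She therefore holds that catalyst is being lost by poisoning, and that extra partner protects it, so she reads the order from these last readings.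

The second chemist answers that the order is asked at a fixed conversion, not a fixed time, and that readings with a scatter of 1 percentage point give only a loose order. She takes the active catalyst as equal at that conversion. Each product takes one coupling partner, so 10% of the two substrates, charged at 10 mM each, takes 2.00 mM. That leaves 8.00 mM of 10.0 mM. Coupling partner charged over coupling partner left is 1.25, the charge-to-remainder ratio. At this conversion the amount used stays the same, so extra charge lands wholly on the remainder, the remainder grows faster in percent than the charge, and on her view the apparent order equals this ratio. My own reckoning is hers, 1.25.

The forecast takes the first chemist's side with 0.5, on the ground that “Extra partner therefore seems to preserve active catalyst”.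

The simulation gives 1.3.

    coupling partner + free catalyst + left-handed substrate → free catalyst + left-handed product (k = 7000 M⁻² min⁻¹)
    coupling partner + free catalyst + right-handed substrate → free catalyst + right-handed product (k = 98.0 M⁻² min⁻¹)
    free catalyst → spent catalyst A (k = 9.80 × 10⁻⁵ min⁻¹)
    free catalyst + impurity → spent catalyst B (k = 7900 M⁻¹ min⁻¹)

The flask's order of 1.3 stands beside the ratio of 1.25. The first chemist's loss of catalyst by poisoning belongs to the early hours of this flask: spent catalyst B stands at 39.5% after 1.00 h and at 41.0% after 5.00 h. In the north run, at the same conversion, the same 2.00 mM comes out of 15 mM, so its charge-to-remainder ratio is 1.15.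

The runs were generated by integration with made-up constants; scatter was added.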